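## Remarks on the design

- Assumption: "safe" is read as chemically robust (few selectivity questions, mild conditions for the prenyl groups and the pyranone).
- Structure check: the key-step precursor and product are consistent with the mechanism. Pyranone C2, C3, C4, C5, C6 become chromone C8a, C4a, C4, C3, C2. One clarification: the Wolff shift exchanges the C8a–acyl bond for a C8a–C8 bond, so the former acyl carbon ends as C5 and the former diazo carbon as C8. The three ring-forming bonds are then C5–C6, C7–C8 and C4a–C5.
- Changes to the precursor design, with the disconnection untouched: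
  - The 4'-oxygen is carried as a triisopropylsilyl ether instead of an acetal, the same group the alkyne delivers to O7. One buffered fluoride step then frees both phenols, and no acid is used once the prenyl groups are in place.
  - The acid is activated as a mixed carbonic anhydride, not as the acid chloride, so no HCl is formed near the prenyl olefins.
  - The O-methylation also esterifies the acid, so a saponification is planned.
  - The terminal siloxyalkyne is made through a C-silylated ynolate.
- Compound 2 is also an article of commerce; buying it would save step 1.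
- Abbreviations: TIPS = triisopropylsilyl; Ar = 3,5-bis(3-methylbut-2-enyl)-4-(triisopropylsilyloxy)phenyl.

## Structural features

The target is a 3-O-methylflavonol: a chromen-4-one (benzo ring A fused to pyranone ring C through the C4a–C8a bond) with free hydroxyls at C5 and C7, a methoxy group at C3, and ring B at C2. Ring B is a 4-hydroxyphenyl joined through the single C2–C1' bond and flanked at C3' and C5' by two 3-methylbut-2-enyl (prenyl) groups. There is no stereocentre and no stereogenic double bond, so the problem is one of regiochemistry and functional-group tolerance. The fragile parts are the two trisubstituted prenyl olefins ortho to a phenol oxygen (acid closes them to 2,2-dimethylchromans), the electron-rich ring A, and the 4-pyranone, which hard nucleophiles open. The real difficulty is to tell four oxygens apart (O3 methylated; O5, O7 and O4' free) and to place two C-prenyl groups ortho to one phenol without O-alkylation. The key step exploits ring A: its oxygens at C5 and C7 are meta to each other with hydrogens at C6 and C8. That is the pattern formed when a ketene carbon (C5) and the oxygen-bearing carbon of a siloxyalkyne (C7) are built into a new benzene ring on the C4a=C8a edge of a 4-pyranone that already carries ring C, the 3-methoxy group and ring B.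

## Logic of the disconnections

**25 to 24.** The O7–Si and O4'–Si bonds are cut. Both phenols must be masked during diazoketone formation and annulation, and one silyl type on both allows a single unmasking. The skeleton does not change. The forward step needs a fluoride source buffered so that the methyl ether, the pyranone and the prenyl olefins are untouched.

**24 to 14 and 19.** The C5–C6, C7–C8 and C4a–C5 bonds are cut, which removes ring A. C5 and C8 go back to the diazoacetyl group of 14, and C6 and C7 to the alkyne 19. Ring A, with its two oxygens already differentiated, then comes from a monocyclic pyranone and a two-carbon piece. The forward step needs a regioselective (2+2) union, light that excites only the diazo group, and a 6π closure onto pyranone C3.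

**14 to 12 (through 13).** The bond between the acyl carbon and the diazo carbon is cut, leaving a carboxylic acid as a robust handle. The forward step needs acyl activation without mineral acid, and a diazoalkane that attacks the activated carbonyl faster than the enone.

**12 to 11, then to 4 and 10.** The ester C–O bond is restored, then the bond between pyranone C6 and C1' (flavone C2–C1') is cut. This is the only bond between the two π systems and it divides the molecule into halves of similar size. The forward coupling must be mild enough for a vinylogous acyl bromide, and the saponification must outrun ring opening.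

**4 to 3 to 2 to 1.** The two O–CH3 bonds, the C6–Br bond and the oxidation level of the C2 side chain are taken back in turn. Compound 1 already has the pyranone, the C5 oxygen and the C2 one-carbon unit. The forward demand is bromination at C6 while the free enol still directs it, before methylation.

**10 to 9 to 7, then to 5 and 6 (with 8).** The C–B bond, the O–Si bond and the two aryl–CH2 bonds ortho to the phenol are cut. The para bromine blocks that position during prenylation and later becomes the coupling handle. The forward demand is C- over O-alkylation.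

**19 to 18, then to 15 and 8.** The terminal C–H is traced to a C–Si bond, then the O–Si and C(sp)–O bonds are cut. The C-silyl group protects the alkyne terminus during oxygen transfer and steers silylation to oxygen. The forward demands are clean oxidation of an acetylide to an ynolate and selective removal of the C-silyl group.

## Other disconnections considered

**Alternative 1:** The cut is at C4a–C4 and C3–C4, with carbon monoxide A4 supplying C4.
- Forward step: zerovalent palladium inserts into the symmetric ring A iodide A1, A4 gives the aroyl palladium species, and the enolate of the ring B ketone A2 is acylated to the diketone A3. Acid would then remove the acetals and close O1–C2 by cyclodehydration.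
- In favour: three simple pieces are joined at once; A1 is symmetric, so ring A poses no regiochemical question; carbonylative α-arylation of ketones is a known reaction type; no diazo compound and no light are needed.
- Against: the iodide has two ortho alkoxy groups and is electron-rich, so insertion and attack on the hindered aroyl palladium species should be slow. The α-methoxy enolate could be O-acylated or arylated without A4. The final acid step has to act on a molecule with two prenyl groups next to the freed 4'-hydroxyl, which invites chroman formation.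
- Comparison: on structure, this builds ring C last from two arenes, while the chosen plan builds ring A last on a finished ring C. On mechanism, it is polar organometallic chemistry against a pericyclic cascade. On step economy, alternative 1 is the better plan, at an expected seven or so steps against thirteen. On differentiation of the oxygens the two are equal. The chosen plan is better in keeping acid away from the prenyl phenol.

**Alternative 2:** The cut is at C3–C4.
- Forward step: SmI2 A7 reduces the ring A aldehyde of the dialdehyde A5 to a ketyl, which adds to the neighbouring aldehyde and gives the cis-3,4-diol A6. Oxidation of both carbinols would give the 3,4-dione, whose enol is the flavonol; O3 would then be methylated and the acetals removed.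
- In favour: the reductive closure is neutral and should tolerate the prenyl groups; six-membered ketyl–carbonyl closures are well known; O3 would be the only free hydroxyl at the methylation stage, so the oxygens are as well differentiated as in the chosen plan.
- Against: three stereocentres are made and all are destroyed again. A two-electron reduction is followed by a four-electron oxidation. A5 contains an α-aryloxy-α-aryl acetaldehyde that enolizes and eliminates easily and is itself laborious to make. An acid deprotection is still needed at the end.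
- Comparison: on structure, it closes ring C between two ready arenes, as alternative 1 does. On mechanism, it is radical-anion chemistry with a redox detour, against a redox-neutral cascade. On step economy it is expected to be no shorter than the chosen plan and probably longer. It is better in avoiding a diazo compound, and equal in regiochemical certainty.

**Alternative 3:** The cuts are at O1–C8a and at the C5–O and C7–O bonds.
- Forward step: the enolate oxygen of the trifluorophenyl diketone A8 displaces the ortho fluoride and closes ring C to the difluoroflavone A9. The alkoxide of allyl alcohol A11 then displaces the C5 and C7 fluorides to give the tris-allyl ether A10. Allyl transfer catalysed by zerovalent palladium would free the three phenols.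
- In favour: ring A is bought whole as a trifluorobenzoyl unit; SNAr ring closure of ortho-fluoroaryl diketones is a known reaction type; the C5 and C7 fluorides are activated ortho and para by the C4 carbonyl; the final deprotection is neutral.
- Against: after the first alkoxide has entered, ring A is deactivated, so the second displacement should need forcing conditions. Under these the allyl aryl ethers may undergo Claisen rearrangement to C6 or C8, and alkoxide may add to C2 and open ring C. Making A8 also raises a C- versus O-acylation question.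
- Comparison: on structure, it keeps ring A intact and makes ring C, the reverse of the chosen plan. On mechanism, it is two-electron polar chemistry throughout. On step economy, it is the better plan, at an expected seven to eight steps. It is equal in avoiding acid after prenylation and better in avoiding diazo compounds and light. The chosen plan is better on selectivity within ring A, since both oxygens are placed in one constitutionally unambiguous event.

Key step: step 12

## Route

Step 1
Reactants: 1 kojic acid
Product: 2 comenic acid (5-hydroxy-4-oxo-4H-pyran-2-carboxylic acid)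
Conditions: O2 (1 atm), 5% Pd/C (cat.), aq NaOH (pH ca. 10), 30 °C; then aq HCl to pH 1
Reagents that add atoms: dioxygen, O=O
Why: Heyns-type aerobic oxidation on a noble metal takes the activated primary alcohol to the carboxylate; the enolate form of the pyranone is stable in cool aqueous alkali and the acid should precipitate on acidification.

Step 2
Reactants: 2 comenic acid
Product: 3 6-bromo-5-hydroxy-4-oxo-4H-pyran-2-carboxylic acid
Conditions: Br2 (1.05 equiv), H2O, 0 → 25 °C
Reagents that add atoms: bromine, BrBr
Why: Electrophilic bromination at C6, the terminus of the C5 enol (the pyranone counterpart of a phenol ortho position); C3 is deactivated by the neighbouring carboxyl group.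

Step 3
Reactants: 3 6-bromo-5-hydroxy-4-oxo-4H-pyran-2-carboxylic acid
Product: 4 methyl 6-bromo-5-methoxy-4-oxo-4H-pyran-2-carboxylate
Conditions: MeI (3 equiv), K2CO3 (2.2 equiv), DMF, 25 °C
Reagents that add atoms: iodomethane, CI
Why: SN2 O-methylation (Williamson type) of the acidic enol and of the carboxylate in one operation; the ester also makes the coupling partner soluble and non-ionic.

Step 4
Reactants: 5 4-bromophenol; 6 prenyl bromide (2.2 equiv)
Product: 7 4-bromo-2,6-bis(3-methylbut-2-enyl)phenol
Conditions: NaH (2.2 equiv), toluene, 0 → 25 °C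
Reagents that add atoms: none
Why: Ortho C-alkylation of a sodium phenoxide ion pair in a non-polar solvent, a known way to ortho,ortho'-diprenylate para-halophenols; the tight Na–O contact shields oxygen, the para position is blocked by bromine, and the dienone tautomerizes back to the phenol after each alkylation.

Step 5
Reactants: 7 4-bromo-2,6-bis(3-methylbut-2-enyl)phenol; 8 triisopropylsilyl trifluoromethanesulfonate
Product: 9 [4-bromo-2,6-bis(3-methylbut-2-enyl)phenoxy]triisopropylsilane
Conditions: 2,6-lutidine, CH2Cl2, 0 → 25 °C
Reagents that add atoms: none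
Why: O-silylation of a hindered phenol with a silyl triflate and a hindered base; the bulky silyl ether between two ortho substituents should resist the bases of steps 6 to 8.

Step 6
Reactants: 9 [4-bromo-2,6-bis(3-methylbut-2-enyl)phenoxy]triisopropylsilane
Product: 10 triisopropyl[2,6-bis(3-methylbut-2-enyl)-4-(4,4,5,5-tetramethyl-1,3,2-dioxaborolan-2-yl)phenoxy]silane
Conditions: B2pin2, Pd(dppf)Cl2 (3 mol %), KOAc, 1,4-dioxane, 85 °C
Reagents that add atoms: bis(pinacolato)diboron, CC1(C)OB(OC1(C)C)B1OC(C)(C)C(C)(C)O1
Why: Miyaura borylation (oxidative addition of zerovalent palladium to the aryl bromide, acetate-assisted transmetalation, reductive elimination); no organolithium is needed and the olefins and silyl ether are inert.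

Step 7
Reactants: 4 methyl 6-bromo-5-methoxy-4-oxo-4H-pyran-2-carboxylate; 10 the aryl pinacol boronate
Product: 11 methyl 5-methoxy-4-oxo-6-Ar-4H-pyran-2-carboxylate
Conditions: Pd(dppf)Cl2 (5 mol %), K3PO4, 1,4-dioxane/H2O (10:1), 70 °C
Reagents that add atoms: none
Why: Suzuki–Miyaura coupling; the C6–Br bond of 4 is a vinylogous acyl bromide and should undergo oxidative addition readily, and the boron sits on an unhindered position of ring B; partial ester hydrolysis would be harmless because step 8 follows.

Step 8
Reactants: 11 methyl 5-methoxy-4-oxo-6-Ar-4H-pyran-2-carboxylate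
Product: 12 5-methoxy-4-oxo-6-Ar-4H-pyran-2-carboxylic acid
Conditions: LiOH·H2O (1.5 equiv), THF/H2O (3:1), 0 °C; then 1 M HCl to pH 3, 0 °C
Reagents that add atoms: lithium hydroxide, [Li+].[OH-]
Why: Saponification of an activated ester (carbonyl on an electron-poor pyranone) should be fast at 0 °C, ahead of conjugate attack on the ring and of cleavage of the hindered aryl silyl ether.

Step 9
Reactants: 12 5-methoxy-4-oxo-6-Ar-4H-pyran-2-carboxylic acid
Product: 14 2-(diazoacetyl)-5-methoxy-6-Ar-4H-pyran-4-one, via isobutyl carbonic mixed anhydride 13 (not isolated)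
Conditions: i-BuOCOCl, N-methylmorpholine, THF, −15 °C; then CH2N2 (Et2O, 2.5 equiv), −15 → 0 °C
Reagents that add atoms: diazomethane, C=[N+]=[N-]; isobutyl chloroformate, CC(C)COC(Cl)=O (its atoms stay only in 13)
Why: Arndt–Eistert-type acylation of diazomethane by a mixed carbonic anhydride, which attacks the more electrophilic pyranoyl carbonyl; no HCl is formed, so the prenyl olefins and silyl ether are not exposed to acid.

Step 10
Reactants: 15 ethynyltrimethylsilane; 8 triisopropylsilyl trifluoromethanesulfonate
Product: 18 trimethyl[(triisopropylsilyloxy)ethynyl]silane, via lithium (trimethylsilyl)acetylide 16 (not isolated), via lithium 2-(trimethylsilyl)ethynolate 17 (not isolated)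
Conditions: n-BuLi, THF, −78 °C; t-BuOOLi (from t-BuOOH and LiN(SiMe3)2), −78 → 0 °C; then 8, −78 → 0 °C
Reagents that add atoms: tert-butyl hydroperoxide, CC(C)(C)OO; n-butyllithium, [Li]CCCC (lithium stays only in 16 and 17)
Why: Electrophilic oxygen transfer from a lithium alkyl peroxide to a lithium acetylide gives the ynolate, a known route to siloxyalkynes; the bulky silyl triflate and the C-silyl group together should direct silylation to oxygen.

Step 11
Reactants: 18 trimethyl[(triisopropylsilyloxy)ethynyl]silane
Product: 19 (triisopropylsilyloxy)acetylene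
Conditions: K2CO3 (0.2 equiv), MeOH, 0 °C; pentane extraction, kept as a toluene solution
Reagents that add atoms: none
Why: Methoxide-catalysed protodesilylation of an alkynyl trimethylsilane; attack at the small C-bound silicon should be much faster than at the hindered O-bound triisopropylsilyl group, and ynol ethers are stable to cold basic methanol.

Step 12
Reactants: 14 2-(diazoacetyl)-5-methoxy-6-Ar-4H-pyran-4-one; 19 (triisopropylsilyloxy)acetylene (2 equiv)
Product: 24 5-hydroxy-3-methoxy-2-Ar-7-(triisopropylsilyloxy)-4H-chromen-4-one, via pyranonylketene 20 (not isolated), via siloxycyclobutenone 21 (not isolated), via dienylketene 22 (not isolated), via cyclohexadienone tautomer 23 (not isolated)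
Conditions: blue LEDs (ca. 440 nm), degassed toluene (0.05 M), 25 °C; then 90 °C in the dark
Reagents that add atoms: none
Why: Excitation of the diazoketone expels N2 and the pyranon-2-yl group migrates (photo-Wolff rearrangement) to give ketene 20. The polarized siloxyalkyne 19 then adds in a (2+2) cycloaddition, its unsubstituted carbon bonding to the ketene carbonyl carbon (C5–C6) and its oxygen-bearing carbon to the ketene α-carbon (C7–C8), to give cyclobutenone 21. On warming, 21 opens by a reversible conrotatory 4π electrocyclic reaction to dienylketene 22, and the isomer with the ketene next to the pyranone closes ring A by a thermally allowed disrotatory 6π electrocyclization across the former pyranone C2=C3 bond (C4a–C5), giving 23. Tautomerization of 23 aromatizes ring A and is helped by the hydrogen bond from the new C5 hydroxyl to the C4 carbonyl. The closest known reaction type is the photo-Wolff variant of the Danheiser benzannulation of aryl, heteroaryl and alkenyl diazomethyl ketones with siloxyalkynes. No stereocentre remains, since the sp3 carbons of 21 and 23 are transient. The selectivity needed is regiochemical: the polarity of 19 puts the silyloxy group at C7 and not C6, and the 6π closure can only reach pyranone C3 because the other neighbour of C2 is the ring oxygen. Visible light, absorbed by the diazo group but not by the aryl pyranone or the product, and excess 19, which outpaces ketene dimerization and the prenyl olefins, should secure chemoselectivity.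

Step 13
Reactants: 24 5-hydroxy-3-methoxy-2-Ar-7-(triisopropylsilyloxy)-4H-chromen-4-one
Product: 25 5,7-dihydroxy-2-[4-hydroxy-3,5-bis(3-methylbut-2-enyl)phenyl]-3-methoxy-4H-chromen-4-one (target)
Conditions: TBAF (2.5 equiv), AcOH (2.5 equiv), THF, 0 → 25 °C
Reagents that add atoms: none
Why: Fluoride-driven cleavage of both aryl silyl ethers (phenoxide leaving groups, strong Si–F bond); the acetic acid buffer keeps the medium near neutral for the flavone and no acid strong enough to cyclize the prenyl phenol is present.

## Compound list

1 | kojic acid, 5-hydroxy-2-(hydroxymethyl)-4H-pyran-4-one | OCc1cc(=O)c(O)co1 | starting material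
2 | comenic acid, 5-hydroxy-4-oxo-4H-pyran-2-carboxylic acid | OC(=O)c1cc(=O)c(O)co1 | intermediate
3 | 6-bromo-5-hydroxy-4-oxo-4H-pyran-2-carboxylic acid | OC(=O)c1cc(=O)c(O)c(Br)o1 | intermediate
4 | methyl 6-bromo-5-methoxy-4-oxo-4H-pyran-2-carboxylate | COC(=O)c1cc(=O)c(OC)c(Br)o1 | intermediate
5 | 4-bromophenol | Oc1ccc(Br)cc1 | starting material
6 | prenyl bromide, 1-bromo-3-methylbut-2-ene | CC(C)=CCBr | starting material
7 | 4-bromo-2,6-bis(3-methylbut-2-enyl)phenol | CC(C)=CCc1cc(Br)cc(CC=C(C)C)c1O | intermediate
8 | triisopropylsilyl trifluoromethanesulfonate | CC(C)[Si](OS(=O)(=O)C(F)(F)F)(C(C)C)C(C)C | starting material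
9 | [4-bromo-2,6-bis(3-methylbut-2-enyl)phenoxy]triisopropylsilane | CC(C)=CCc1cc(Br)cc(CC=C(C)C)c1O[Si](C(C)C)(C(C)C)C(C)C | intermediate
10 | triisopropyl[2,6-bis(3-methylbut-2-enyl)-4-(4,4,5,5-tetramethyl-1,3,2-dioxaborolan-2-yl)phenoxy]silane | CC(C)=CCc1cc(B2OC(C)(C)C(C)(C)O2)cc(CC=C(C)C)c1O[Si](C(C)C)(C(C)C)C(C)C | intermediate
11 | methyl 5-methoxy-4-oxo-6-[3,5-bis(3-methylbut-2-enyl)-4-(triisopropylsilyloxy)phenyl]-4H-pyran-2-carboxylate | COC(=O)c1cc(=O)c(OC)c(-c2cc(CC=C(C)C)c(O[Si](C(C)C)(C(C)C)C(C)C)c(CC=C(C)C)c2)o1 | intermediate
12 | 5-methoxy-4-oxo-6-[3,5-bis(3-methylbut-2-enyl)-4-(triisopropylsilyloxy)phenyl]-4H-pyran-2-carboxylic acid | OC(=O)c1cc(=O)c(OC)c(-c2cc(CC=C(C)C)c(O[Si](C(C)C)(C(C)C)C(C)C)c(CC=C(C)C)c2)o1 | intermediate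
13 | mixed anhydride of 12 with isobutyl hydrogen carbonate | CC(C)COC(=O)OC(=O)c1cc(=O)c(OC)c(-c2cc(CC=C(C)C)c(O[Si](C(C)C)(C(C)C)C(C)C)c(CC=C(C)C)c2)o1 | intermediate (not isolated)
14 | 2-(diazoacetyl)-5-methoxy-6-[3,5-bis(3-methylbut-2-enyl)-4-(triisopropylsilyloxy)phenyl]-4H-pyran-4-one | [N-]=[N+]=CC(=O)c1cc(=O)c(OC)c(-c2cc(CC=C(C)C)c(O[Si](C(C)C)(C(C)C)C(C)C)c(CC=C(C)C)c2)o1 | intermediate
15 | ethynyltrimethylsilane | C#C[Si](C)(C)C | starting material
16 | lithium (trimethylsilyl)acetylide | [Li]C#C[Si](C)(C)C | intermediate (not isolated)
17 | lithium 2-(trimethylsilyl)ethynolate | [Li+].[O-]C#C[Si](C)(C)C | intermediate (not isolated)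
18 | trimethyl[(triisopropylsilyloxy)ethynyl]silane | C[Si](C)(C)C#CO[Si](C(C)C)(C(C)C)C(C)C | intermediate
19 | (triisopropylsilyloxy)acetylene | C#CO[Si](C(C)C)(C(C)C)C(C)C | intermediate
20 | 2-{5-methoxy-4-oxo-6-[3,5-bis(3-methylbut-2-enyl)-4-(triisopropylsilyloxy)phenyl]-4H-pyran-2-yl}ethenone (ketene) | O=C=Cc1cc(=O)c(OC)c(-c2cc(CC=C(C)C)c(O[Si](C(C)C)(C(C)C)C(C)C)c(CC=C(C)C)c2)o1 | intermediate (not isolated)
21 | 4-{5-methoxy-4-oxo-6-[3,5-bis(3-methylbut-2-enyl)-4-(triisopropylsilyloxy)phenyl]-4H-pyran-2-yl}-3-(triisopropylsilyloxy)cyclobut-2-en-1-one (racemic) | O=C1C=C(O[Si](C(C)C)(C(C)C)C(C)C)C1c1cc(=O)c(OC)c(-c2cc(CC=C(C)C)c(O[Si](C(C)C)(C(C)C)C(C)C)c(CC=C(C)C)c2)o1 | intermediate (not isolated)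
22 | (3E)-4-{5-methoxy-4-oxo-6-[3,5-bis(3-methylbut-2-enyl)-4-(triisopropylsilyloxy)phenyl]-4H-pyran-2-yl}-3-(triisopropylsilyloxy)buta-1,3-dien-1-one (ketene carbon and pyranone on the same side of the C3=C4 bond) | O=C=C/C(O[Si](C(C)C)(C(C)C)C(C)C)=C\c1cc(=O)c(OC)c(-c2cc(CC=C(C)C)c(O[Si](C(C)C)(C(C)C)C(C)C)c(CC=C(C)C)c2)o1 | intermediate (not isolated)
23 | 3-methoxy-2-[3,5-bis(3-methylbut-2-enyl)-4-(triisopropylsilyloxy)phenyl]-7-(triisopropylsilyloxy)-4aH-chromene-4,5-dione (racemic keto tautomer of 24) | COC1=C(c2cc(CC=C(C)C)c(O[Si](C(C)C)(C(C)C)C(C)C)c(CC=C(C)C)c2)OC2=CC(O[Si](C(C)C)(C(C)C)C(C)C)=CC(=O)C2C1=O | intermediate (not isolated)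
24 | 5-hydroxy-3-methoxy-2-[3,5-bis(3-methylbut-2-enyl)-4-(triisopropylsilyloxy)phenyl]-7-(triisopropylsilyloxy)-4H-chromen-4-one | COc1c(-c2cc(CC=C(C)C)c(O[Si](C(C)C)(C(C)C)C(C)C)c(CC=C(C)C)c2)oc2cc(O[Si](C(C)C)(C(C)C)C(C)C)cc(O)c2c1=O | intermediate
25 | 5,7-dihydroxy-2-[4-hydroxy-3,5-bis(3-methylbut-2-enyl)phenyl]-3-methoxy-4H-chromen-4-one | COc1c(-c2cc(CC=C(C)C)c(O)c(CC=C(C)C)c2)oc2cc(O)cc(O)c2c1=O | target

## Step count and least certain steps

Total step count: 13. Longest linear sequence: 8 steps (steps 1, 2, 3, 7, 8, 9, 12, 13 from 1; the ring B branch, steps 4, 5, 6, 7, 8, 9, 12, 13 from 5, is equally long).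

**Step 12 (key step).** The ketene may be diverted before the (2+2) union, by dimerization or by reaction of the excited diazoketone with a prenyl olefin. The thermal ring opening and 6π closure onto the cross-conjugated pyranone carbon may also stall at the cyclobutenone stage, because that C=C bond is a poorer 2π partner than an arene or simple alkene. The fallback gives up the annulation of ring A and builds ring C by the classical diketone route, starting from 9. Bromine–lithium exchange (n-BuLi, THF, −78 °C) would give the aryllithium F1, and CO2 would convert it to 3,5-bis(3-methylbut-2-enyl)-4-(triisopropylsilyloxy)benzoic acid F2. 1-Chloro-N,N,2-trimethylprop-1-en-1-amine would turn F2 into the acid chloride F3 under neutral conditions. The polyanion (LiN(SiMe3)2, THF, −78 °C) of 2-methoxy-1-(2,4,6-trihydroxyphenyl)ethanone F4 (purchasable, or one Houben–Hoesch step) would be C-acylated by F3 to the Baker–Venkataraman-type diketone F5. Warming F5 in acetic acid would cyclodehydrate it to the 4'-O-silyl flavone F6, and the conditions of step 13 would then give 25.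

**Step 10.** Oxygen transfer to the silylacetylide may be incomplete, the alkoxide formed may cleave the C–Si bond before silylation, or some silylation may occur on carbon. The fallback starts from 8 and makes the same ynolate by another known route. (Trimethylsilyl)diazomethane F7 would be lithiated (n-BuLi, THF, −78 °C) to lithium (trimethylsilyl)diazomethanide F8, which takes up carbon monoxide with loss of N2 to give 17. Silylation with 8 returns to the route at 18.

**Step 11.** Loss of the O-silyl group or addition of methanol across the ynol ether may compete with C-desilylation, and the volatile product may be lost on concentration. The fallback skips step 11 and removes the C-silyl group after the annulation. Compound 18 would be used with 14 under the conditions of step 12. The cascade would pass through the C-silylated cyclobutenone F9, dienylketene F10 and cyclohexadienone F11 to the 6-trimethylsilyl flavone F12. In F12 the silicon sits on the carbon between the two ring A oxygens, where ipso-protodesilylation is very easy. The buffered fluoride of step 13 should therefore remove all three silyl groups and return to the route at 25.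

**Step 9.** The diazoalkane may add as a 1,3-dipole to the electron-poor C2=C3 bond of the pyranone, or attack the carbonate carbonyl of the mixed anhydride. The fallback avoids diazomethane and starts from 12. Carbodiimide coupling with N,O-dimethylhydroxylamine would give the Weinreb amide F13. MeMgBr (THF, −78 °C) would give the methyl ketone F14. Trifluoroacetylation (LiN(SiMe3)2, 2,2,2-trifluoroethyl trifluoroacetate, −78 °C) would give the diketone F15. Detrifluoroacetylative diazo transfer with methanesulfonyl azide (Et3N, H2O, MeCN) returns to the route at 14.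

**Step 4.** O-Alkylation, stopping at the mono-prenyl stage, and cyclization of an ortho-prenyl phenoxide to a chroman may all lower the return, because the ambident phenoxide is controlled only by solvent and counter-ion. The fallback introduces each prenyl group through an ether and a sigmatropic shift, starting from 5. Tsuji–Trost O-alkylation with tert-butyl 2-methylbut-3-en-2-yl carbonate F16 (Pd(PPh3)4 cat., THF, 0 °C) would give 1-bromo-4-[(2-methylbut-3-en-2-yl)oxy]benzene F17. Aromatic Claisen rearrangement (toluene, 110 °C) would give 4-bromo-2-(3-methylbut-2-enyl)phenol F18. A second O-alkylation with F16 would give 4-bromo-1-[(2-methylbut-3-en-2-yl)oxy]-2-(3-methylbut-2-enyl)benzene F19, and a second Claisen rearrangement returns to the route at 7.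

## Further compounds

F1 | step 12 | [3,5-bis(3-methylbut-2-enyl)-4-(triisopropylsilyloxy)phenyl]lithium | [Li]c1cc(CC=C(C)C)c(O[Si](C(C)C)(C(C)C)C(C)C)c(CC=C(C)C)c1
F2 | step 12 | 3,5-bis(3-methylbut-2-enyl)-4-(triisopropylsilyloxy)benzoic acid | OC(=O)c1cc(CC=C(C)C)c(O[Si](C(C)C)(C(C)C)C(C)C)c(CC=C(C)C)c1
F3 | step 12 | 3,5-bis(3-methylbut-2-enyl)-4-(triisopropylsilyloxy)benzoyl chloride | ClC(=O)c1cc(CC=C(C)C)c(O[Si](C(C)C)(C(C)C)C(C)C)c(CC=C(C)C)c1
F4 | step 12 | 2-methoxy-1-(2,4,6-trihydroxyphenyl)ethanone | COCC(=O)c1c(O)cc(O)cc1O
F5 | step 12 | 2-methoxy-1-[3,5-bis(3-methylbut-2-enyl)-4-(triisopropylsilyloxy)phenyl]-3-(2,4,6-trihydroxyphenyl)propane-1,3-dione (racemic, enolizable) | COC(C(=O)c1c(O)cc(O)cc1O)C(=O)c1cc(CC=C(C)C)c(O[Si](C(C)C)(C(C)C)C(C)C)c(CC=C(C)C)c1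
F6 | step 12 | 5,7-dihydroxy-3-methoxy-2-[3,5-bis(3-methylbut-2-enyl)-4-(triisopropylsilyloxy)phenyl]-4H-chromen-4-one | COc1c(-c2cc(CC=C(C)C)c(O[Si](C(C)C)(C(C)C)C(C)C)c(CC=C(C)C)c2)oc2cc(O)cc(O)c2c1=O
F7 | step 10 | (trimethylsilyl)diazomethane | C[Si](C)(C)C=[N+]=[N-]
F8 | step 10 | lithium (trimethylsilyl)diazomethanide | [Li]C(=[N+]=[N-])[Si](C)(C)C
F9 | step 11 | 4-{5-methoxy-4-oxo-6-[3,5-bis(3-methylbut-2-enyl)-4-(triisopropylsilyloxy)phenyl]-4H-pyran-2-yl}-3-(triisopropylsilyloxy)-2-(trimethylsilyl)cyclobut-2-en-1-one (racemic) | O=C1C([Si](C)(C)C)=C(O[Si](C(C)C)(C(C)C)C(C)C)C1c1cc(=O)c(OC)c(-c2cc(CC=C(C)C)c(O[Si](C(C)C)(C(C)C)C(C)C)c(CC=C(C)C)c2)o1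
F10 | step 11 | (3E)-4-{5-methoxy-4-oxo-6-[3,5-bis(3-methylbut-2-enyl)-4-(triisopropylsilyloxy)phenyl]-4H-pyran-2-yl}-3-(triisopropylsilyloxy)-2-(trimethylsilyl)buta-1,3-dien-1-one | O=C=C([Si](C)(C)C)/C(O[Si](C(C)C)(C(C)C)C(C)C)=C\c1cc(=O)c(OC)c(-c2cc(CC=C(C)C)c(O[Si](C(C)C)(C(C)C)C(C)C)c(CC=C(C)C)c2)o1
F11 | step 11 | 3-methoxy-2-[3,5-bis(3-methylbut-2-enyl)-4-(triisopropylsilyloxy)phenyl]-7-(triisopropylsilyloxy)-6-(trimethylsilyl)-4aH-chromene-4,5-dione (racemic) | COC1=C(c2cc(CC=C(C)C)c(O[Si](C(C)C)(C(C)C)C(C)C)c(CC=C(C)C)c2)OC2=CC(O[Si](C(C)C)(C(C)C)C(C)C)=C([Si](C)(C)C)C(=O)C2C1=O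
F12 | step 11 | 5-hydroxy-3-methoxy-2-[3,5-bis(3-methylbut-2-enyl)-4-(triisopropylsilyloxy)phenyl]-7-(triisopropylsilyloxy)-6-(trimethylsilyl)-4H-chromen-4-one | COc1c(-c2cc(CC=C(C)C)c(O[Si](C(C)C)(C(C)C)C(C)C)c(CC=C(C)C)c2)oc2cc(O[Si](C(C)C)(C(C)C)C(C)C)c([Si](C)(C)C)c(O)c2c1=O
F13 | step 9 | N,5-dimethoxy-N-methyl-4-oxo-6-[3,5-bis(3-methylbut-2-enyl)-4-(triisopropylsilyloxy)phenyl]-4H-pyran-2-carboxamide | CON(C)C(=O)c1cc(=O)c(OC)c(-c2cc(CC=C(C)C)c(O[Si](C(C)C)(C(C)C)C(C)C)c(CC=C(C)C)c2)o1
F14 | step 9 | 2-acetyl-5-methoxy-6-[3,5-bis(3-methylbut-2-enyl)-4-(triisopropylsilyloxy)phenyl]-4H-pyran-4-one | CC(=O)c1cc(=O)c(OC)c(-c2cc(CC=C(C)C)c(O[Si](C(C)C)(C(C)C)C(C)C)c(CC=C(C)C)c2)o1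
F15 | step 9 | 4,4,4-trifluoro-1-{5-methoxy-4-oxo-6-[3,5-bis(3-methylbut-2-enyl)-4-(triisopropylsilyloxy)phenyl]-4H-pyran-2-yl}butane-1,3-dione | O=C(CC(=O)C(F)(F)F)c1cc(=O)c(OC)c(-c2cc(CC=C(C)C)c(O[Si](C(C)C)(C(C)C)C(C)C)c(CC=C(C)C)c2)o1
F16 | step 4 | tert-butyl 2-methylbut-3-en-2-yl carbonate | CC(C)(C)OC(=O)OC(C)(C)C=C
F17 | step 4 | 1-bromo-4-[(2-methylbut-3-en-2-yl)oxy]benzene | C=CC(C)(C)Oc1ccc(Br)cc1
F18 | step 4 | 4-bromo-2-(3-methylbut-2-enyl)phenol | CC(C)=CCc1cc(Br)ccc1O
F19 | step 4 | 4-bromo-1-[(2-methylbut-3-en-2-yl)oxy]-2-(3-methylbut-2-enyl)benzene | C=CC(C)(C)Oc1ccc(Br)cc1CC=C(C)C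
A1 | alternative 1 | 2-iodo-1,3,5-tris(methoxymethoxy)benzene | COCOc1cc(OCOC)c(I)c(OCOC)c1
A2 | alternative 1 | 2-methoxy-1-[4-(methoxymethoxy)-3,5-bis(3-methylbut-2-enyl)phenyl]ethanone | COCC(=O)c1cc(CC=C(C)C)c(OCOC)c(CC=C(C)C)c1
A3 | alternative 1 | 2-methoxy-1-[4-(methoxymethoxy)-3,5-bis(3-methylbut-2-enyl)phenyl]-3-[2,4,6-tris(methoxymethoxy)phenyl]propane-1,3-dione (racemic, enolizable) | COCOc1cc(OCOC)c(C(=O)C(OC)C(=O)c2cc(CC=C(C)C)c(OCOC)c(CC=C(C)C)c2)c(OCOC)c1
A4 | alternative 1 | carbon monoxide | [C-]#[O+]
A5 | alternative 2 | 2-[2-formyl-3,5-bis(methoxymethoxy)phenoxy]-2-[4-(methoxymethoxy)-3,5-bis(3-methylbut-2-enyl)phenyl]acetaldehyde (racemic) | O=CC(Oc1cc(OCOC)cc(OCOC)c1C=O)c1cc(CC=C(C)C)c(OCOC)c(CC=C(C)C)c1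
A6 | alternative 2 | 2,3-trans-3,4-cis-2-[4-(methoxymethoxy)-3,5-bis(3-methylbut-2-enyl)phenyl]-5,7-bis(methoxymethoxy)chromane-3,4-diol (racemic, relative configuration drawn) | O[C@@H]1[C@H](O)[C@@H](c2cc(CC=C(C)C)c(OCOC)c(CC=C(C)C)c2)Oc2cc(OCOC)cc(OCOC)c21
A7 | alternative 2 | samarium diiodide | I[Sm]I
A8 | alternative 3 | 2-methoxy-1-[4-(allyloxy)-3,5-bis(3-methylbut-2-enyl)phenyl]-3-(2,4,6-trifluorophenyl)propane-1,3-dione (racemic, enolizable) | COC(C(=O)c1c(F)cc(F)cc1F)C(=O)c1cc(CC=C(C)C)c(OCC=C)c(CC=C(C)C)c1
A9 | alternative 3 | 2-[4-(allyloxy)-3,5-bis(3-methylbut-2-enyl)phenyl]-5,7-difluoro-3-methoxy-4H-chromen-4-one | COc1c(-c2cc(CC=C(C)C)c(OCC=C)c(CC=C(C)C)c2)oc2cc(F)cc(F)c2c1=O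
A10 | alternative 3 | 5,7-bis(allyloxy)-2-[4-(allyloxy)-3,5-bis(3-methylbut-2-enyl)phenyl]-3-methoxy-4H-chromen-4-one | COc1c(-c2cc(CC=C(C)C)c(OCC=C)c(CC=C(C)C)c2)oc2cc(OCC=C)cc(OCC=C)c2c1=O
A11 | alternative 3 | allyl alcohol, prop-2-en-1-ol | C=CCO
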